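All runs are calculated from invented constants, noise included.

If each target takes one dissolved gas, as I assumed, the balance to write for this flask was that of the gas, since saturation holds 0.533 of the substrate charge, less than the charge itself.

| flask | substrate | gas phase | catalyst | remark | time |
|---|---|---|---|---|---|
| alpha | 25 mM | 9.6 mM (held) | 2.5 mol% | run made earlier |  |
| delta | 40 mM | 9.6 mM (held) | 2.5 mol% | run made earlier |  |
| flask | 18 mM | 9.6 mM (held) | 2.5 mol% |  | 40 min |

| run | time / min | target / % |
|---|---|---|
| alpha | 2.00 | 1.4 |
| alpha | 3.00 | 0.6 |
| alpha | 5.00 | 2.6 |
| alpha | 8.00 | 7.4 |
| alpha | 15.0 | 12.5 |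
| alpha | 25.0 | 21.4 |
| delta | 1.50 | 0.4 |
| delta | 5.00 | 3.1 |
| delta | 8.00 | 6.3 |
| delta | 12.0 | 9.3 |
| delta | 20.0 | 13.1 |
| delta | 25.0 | 14.6 |

(scatter of a reading: 0.5 percentage points)

- target at 40 min, in percent of the substrate charged
- concentration of dissolved gas in solution at 40 min, in percent of saturation

- at the start none of the gas phase is in solution

Dissolved gas started at nothing. I took its entry as proportional to the gap from saturation, so entry was greatest into empty solution, and I called that greatest entry the ceiling. While dissolved gas holds steady (the quasi-steady state), entry equals use, so the gap, as a fraction of saturation, equals use over ceiling.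

I read both from the runs, counting target as gas used. Delta's steep stretch, from 5.00 min to 12.0 min, gained 0.00886 min⁻¹ of its charge, and I used that pace on delta's 40 mM as the ceiling: an estimate from scattered readings, and a low one, since entry had to cover at least that use. Alpha's later stretch gained 0.00824 min⁻¹, about the same pace, so I took it for the flask too.

At a fixed pace, use grows with the charge. I named the starving charge, the substrate charge whose use at alpha's pace equals the ceiling: 43.0 mM. The flask's charge is 0.418 of that, so I expected dissolved gas at 58.2 % of saturation, and alpha's pace over 40 min gave 33.0 % target.

The forecast, holding that “Dissolved gas should sit near saturation”, gave 31 % target (23 % to 39 %) and 85 % of saturation (62 % to 97 %), higher than my fill.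

The flask gave 32.2 % target and dissolved gas at 61.4 % of saturation.

    gas phase ⇌ dissolved gas, rate k1*(csat - [dissolved gas]) (kL = 0.0660 min⁻¹)
    substrate + target → side product (k = 2.00 M⁻¹ min⁻¹)
    target + catalyst ⇌ isomer of the product + catalyst, rate k3*[catalyst]*[target] forward; the back reaction follows from the equilibrium constant (K = 11.0, k = 1.70 M⁻¹ min⁻¹)
    substrate + dissolved gas + catalyst → catalyst + target (k = 9700 M⁻² min⁻¹)

The flask's dissolved gas stood 3.2 percentage points above my fill. The flask's target stood at 32.2 % because of the bottleneck of the passage of gas phase into dissolved gas together with the turning of substrate + target into side product: the same flask gives 52.2 % without that bottleneck and 49.9 % without that step.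

A neighbour flask with 7.2 mM substrate, at the same catalyst loading and time, carries 0.167 of the starving charge, which gives a fill of 83.3 %. Computed, that neighbour held dissolved gas at 83.4 % of saturation at 40.0 min, with 26.6 % target.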